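**Numbering and reading of the target (one-line assumption):** C1 is the lactone carbonyl and C27 the terminal CH2 of the side chain; the SMILES is read as 4R,15S,21S with 6E,8Z,10Z,16E,18Z,24E.

## Retrosynthetic overview

1. The only ring, the 22-membered lactone, is closed at C7–C8 by an intramolecular Sonogashira coupling; the 8Z and 18Z alkenes then come from one Zn(Cu/Ag) semi-reduction of the two conjugated ring alkynes.
2. The C1–O–C21 ester is made beforehand by carbodiimide esterification of fragment A (C1–C7 acid, C7 vinyl iodide) with the C21 alcohol.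
3. C17–C18 is made by Sonogashira coupling of fragment B (C8–C17: silyl-capped Z-enyne, C15 silyl ether, C17 vinyl iodide) with fragment C (C18–C27 homopropargylic alcohol).
4. Fragment A: Evans alkylation (C4), then enol triflate/Reformatsky coupling. Fragment B: CBS reduction of an iodoenone (C15), then Z-Wittig. Fragment C: (S)-epichlorohydrin (C21), carboalumination and Stille vinylation.

## Fragment A (C1–C7)

Step 1
Reactants: 1 (4S)-4-benzyl-3-propanoyl-1,3-oxazolidin-2-one; 2 3-bromo-1-(trimethylsilyl)prop-1-yne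
Product: 4 (4S)-4-benzyl-3-[(2R)-2-methyl-5-(trimethylsilyl)pent-4-ynoyl]-1,3-oxazolidin-2-one, via sodium enolate 3 (not isolated)
Conditions: NaN(SiMe3)2, THF, −78 °C; then 2, −78 → −40 °C
Reagents that add atoms: none
Why: Evans asymmetric alkylation; the chelated Z-enolate is alkylated on the face away from the benzyl group, which sets C4 as R.

Step 2
Reactants: 4 (4S)-4-benzyl-3-[(2R)-2-methyl-5-(trimethylsilyl)pent-4-ynoyl]-1,3-oxazolidin-2-one
Product: 5 (2R)-N-methoxy-N,2-dimethyl-5-(trimethylsilyl)pent-4-ynamide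
Conditions: MeONHMe·HCl, Me3Al, CH2Cl2, 0 °C → rt; 1 M HCl work-up
Reagents that add atoms: N,O-dimethylhydroxylamine hydrochloride, CNOC.Cl
Why: Weinreb transamidation with the aluminium amide cleaves the auxiliary at the exocyclic carbonyl without touching the α-stereocentre.

Step 3
Reactants: 5 (2R)-N-methoxy-N,2-dimethyl-5-(trimethylsilyl)pent-4-ynamide
Product: 6 (3R)-3-methyl-6-(trimethylsilyl)hex-5-yn-2-one
Conditions: MeMgBr, THF, 0 °C; aq. NH4Cl
Reagents that add atoms: methylmagnesium bromide, C[Mg]Br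
Why: Weinreb ketone synthesis; the chelated tetrahedral adduct stops at the methyl ketone, whose methyl becomes the exo-methylene carbon.

Step 4
Reactants: 6 (3R)-3-methyl-6-(trimethylsilyl)hex-5-yn-2-one
Product: 8 (3R)-3-methyl-6-(trimethylsilyl)hex-1-en-5-yn-2-yl trifluoromethanesulfonate, via potassium enolate 7 (not isolated)
Conditions: KN(SiMe3)2, THF, −78 °C; then PhNTf2, −78 → 0 °C
Reagents that add atoms: N-phenylbis(trifluoromethanesulfonimide), O=S(=O)(N(c1ccccc1)S(=O)(=O)C(F)(F)F)C(F)(F)F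
Why: Kinetic enolisation at the methyl group followed by O-triflation (enol triflate formation) leaves the C4 methine, and so the R centre, untouched.

Step 5
Reactants: 8 (3R)-3-methyl-6-(trimethylsilyl)hex-1-en-5-yn-2-yl trifluoromethanesulfonate
Product: 9 methyl (4R)-4-methyl-3-methylidene-7-(trimethylsilyl)hept-6-ynoate
Conditions: BrZnCH2CO2Me (2 equiv, from methyl bromoacetate and Zn dust in THF), Pd(PPh3)4 (5 mol %), THF, 55 °C
Reagents that add atoms: (2-methoxy-2-oxoethyl)zinc bromide, COC(=O)C[Zn]Br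
Why: Negishi-type cross-coupling of the Reformatsky zinc enolate with the vinyl triflate gives the β,γ-unsaturated ester with the exo-methylene already in place.

Step 6
Reactants: 9 methyl (4R)-4-methyl-3-methylidene-7-(trimethylsilyl)hept-6-ynoate
Product: 10 methyl (4R)-4-methyl-3-methylidenehept-6-ynoate
Conditions: AgNO3 (10 mol %), MeOH/H2O/CH2Cl2, rt
Reagents that add atoms: none
Why: Silver-catalysed protodesilylation frees the alkyne under neutral conditions, so the exo-methylene does not migrate into conjugation.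

Step 7
Reactants: 10 methyl (4R)-4-methyl-3-methylidenehept-6-ynoate
Product: 12 methyl (4R,6E)-7-iodo-4-methyl-3-methylidenehept-6-enoate, via alkenylzirconocene chloride 11 (not isolated)
Conditions: Cp2Zr(H)Cl (1.3 equiv), THF, rt, 20 min, dark; then I2, THF, 0 °C
Reagents that add atoms: iodine, II
Why: Schwartz hydrozirconation adds H–Zr syn to the terminal alkyne much faster than to the ester or the 1,1-disubstituted alkene, and iodinolysis with retention gives the 6E vinyl iodide.

Step 8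
Reactants: 12 methyl (4R,6E)-7-iodo-4-methyl-3-methylidenehept-6-enoate
Product: 13 (4R,6E)-7-iodo-4-methyl-3-methylidenehept-6-enoic acid (fragment A)
Conditions: Me3SnOH (4 equiv), 1,2-dichloroethane, 70 °C; 1 M HCl wash
Reagents that add atoms: trimethyltin hydroxide, C[Sn](C)(C)O
Why: Neutral ester hydrolysis with Me3SnOH avoids the basic conditions that would move the exo-methylene into conjugation.

## Fragment B (C8–C17)

Step 9
Reactants: 14 prop-2-yn-1-ol
Product: 16 (2E)-3-iodo-2-methylprop-2-en-1-ol, via alkenylalane 15 (not isolated)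
Conditions: Me3Al (3 equiv), Cp2ZrCl2 (0.25 equiv), CH2Cl2, 0 °C → rt; then I2, THF, −30 → 0 °C
Reagents that add atoms: trimethylaluminium, C[Al](C)C; iodine, II
Why: Negishi zirconium-catalysed carboalumination adds Me–Al syn across the alkyne and iodinolysis with retention gives the E trisubstituted vinyl iodide (the C16=C17 geometry).

Step 10
Reactants: 16 (2E)-3-iodo-2-methylprop-2-en-1-ol
Product: 17 (2E)-3-iodo-2-methylprop-2-enal
Conditions: MnO2 (activated, excess), CH2Cl2, rt, dark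
Reagents that add atoms: none
Why: Selective allylic alcohol oxidation with MnO2 stops at the enal and does not touch the vinyl iodide.

Step 11
Reactants: 17 (2E)-3-iodo-2-methylprop-2-enal; 18 1-bromo-4-chlorobutane
Product: 20 rac-(1E)-7-chloro-1-iodo-2-methylhept-1-en-3-ol, via Grignard reagent 19 (not isolated)
Conditions: 18, Mg, THF, rt; then 17, THF, −78 °C; aq. NH4Cl
Reagents that add atoms: none
Why: Grignard 1,2-addition; Mg inserts into C–Br only, and at −78 °C addition to the aldehyde outruns iodine–magnesium exchange.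

Step 12
Reactants: 20 rac-(1E)-7-chloro-1-iodo-2-methylhept-1-en-3-ol
Product: 21 (1E)-7-chloro-1-iodo-2-methylhept-1-en-3-one
Conditions: Dess–Martin periodinane, CH2Cl2, 0 °C → rt
Reagents that add atoms: none
Why: Dess–Martin oxidation gives the enone needed for a reagent-controlled reduction.

Step 13
Reactants: 21 (1E)-7-chloro-1-iodo-2-methylhept-1-en-3-one
Product: 22 (1E,3S)-7-chloro-1-iodo-2-methylhept-1-en-3-ol
Conditions: (R)-2-methyl-CBS-oxazaborolidine [(R)-1-methyl-3,3-diphenyltetrahydro-1H,3H-pyrrolo[1,2-c][1,3,2]oxazaborole] (20 mol %), BH3·SMe2, THF, −30 °C; MeOH quench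
Reagents that add atoms: none
Why: Corey–Bakshi–Shibata reduction; the α-methyl-β-iodovinyl group is the large substituent, so the (R)-catalyst delivers hydride to the face that gives the 3S allylic alcohol (C15).

Step 14
Reactants: 22 (1E,3S)-7-chloro-1-iodo-2-methylhept-1-en-3-ol
Product: 23 tert-butyl{[(1E,3S)-7-chloro-1-iodo-2-methylhept-1-en-3-yl]oxy}dimethylsilane
Conditions: TBSCl, imidazole, DMF, rt
Reagents that add atoms: tert-butyldimethylsilyl chloride, CC(C)(C)[Si](C)(C)Cl
Why: Standard silylation protects the C15 hydroxyl up to the last step.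

Step 15
Reactants: 23 tert-butyl{[(1E,3S)-7-chloro-1-iodo-2-methylhept-1-en-3-yl]oxy}dimethylsilane
Product: 25 [(5S,6E)-5-[(tert-butyldimethylsilyl)oxy]-7-iodo-6-methylhept-6-en-1-yl]triphenylphosphonium iodide, via primary iodide 24 (not isolated)
Conditions: NaI, PPh3, MeCN, 80 °C, dark, 36 h
Reagents that add atoms: triphenylphosphine, c1ccc(cc1)P(c1ccccc1)c1ccccc1; sodium iodide, [Na+].[I-]
Why: Finkelstein exchange followed by SN2 quaternisation occurs only at the primary carbon, since the vinyl iodide is inert to PPh3.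

Step 16
Reactants: 25 [(5S,6E)-5-[(tert-butyldimethylsilyl)oxy]-7-iodo-6-methylhept-6-en-1-yl]triphenylphosphonium iodide; 26 3-(trimethylsilyl)prop-2-ynal
Product: 28 tert-butyl{[(1E,3S,7Z)-1-iodo-2-methyl-10-(trimethylsilyl)deca-1,7-dien-9-yn-3-yl]oxy}dimethylsilane (fragment B), via phosphorus ylide 27 (not isolated)
Conditions: NaN(SiMe3)2, THF, −78 °C; then 26, −78 → 0 °C
Reagents that add atoms: none
Why: Wittig olefination of a non-stabilised ylide under lithium-free conditions is Z-selective and sets the C10=C11 Z alkene; the amide base does not touch the vinyl iodide.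

## Fragment C (C18–C27)

Step 17
Reactants: 29 (2S)-2-(chloromethyl)oxirane [(S)-epichlorohydrin]; 30 1-(trimethylsilyl)prop-1-yne
Product: 32 (2S)-1-chloro-6-(trimethylsilyl)hex-5-yn-2-ol, via propargyllithium reagent 31 (not isolated)
Conditions: 30, n-BuLi, THF, −78 → −20 °C; then −78 °C, BF3·OEt2, 29; aq. NH4Cl
Reagents that add atoms: none
Why: BF3-promoted SN2 opening of the epoxide at its CH2 by the silylpropargyl anion leaves the stereocentre untouched, so the S centre of epichlorohydrin becomes C21.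

Step 18
Reactants: 32 (2S)-1-chloro-6-(trimethylsilyl)hex-5-yn-2-ol
Product: 33 (2S)-1-chlorohex-5-yn-2-ol
Conditions: AgNO3 (10 mol %), MeOH/H2O/CH2Cl2, rt
Reagents that add atoms: none
Why: Silver-catalysed protodesilylation is neutral, so the chlorohydrin does not close to the epoxide before the carboalumination.

Step 19
Reactants: 33 (2S)-1-chlorohex-5-yn-2-ol
Product: 35 (2S,5E)-1-chloro-6-iodo-5-methylhex-5-en-2-ol, via alkenylalane 34 (not isolated)
Conditions: Me3Al (3 equiv), Cp2ZrCl2 (0.3 equiv), CH2Cl2, 0 °C → rt; then I2, THF, −30 °C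
Reagents that add atoms: trimethylaluminium, C[Al](C)C; iodine, II
Why: Negishi carboalumination (syn Me–Al addition, as for pent-4-yn-1-ol) and iodinolysis fix the E geometry of the later C24=C25 alkene.

Step 20
Reactants: 35 (2S,5E)-1-chloro-6-iodo-5-methylhex-5-en-2-ol
Product: 36 (2S,5E)-1-chloro-5-methylocta-5,7-dien-2-ol
Conditions: tributyl(vinyl)stannane, PdCl2(MeCN)2 (5 mol %), DMF, rt
Reagents that add atoms: tributyl(vinyl)stannane, C=C[Sn](CCCC)(CCCC)CCCC
Why: Stille coupling proceeds with retention at the vinyl iodide and gives the E terminal diene.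

Step 21
Reactants: 36 (2S,5E)-1-chloro-5-methylocta-5,7-dien-2-ol
Product: 37 (2S)-2-[(3E)-3-methylhexa-3,5-dien-1-yl]oxirane
Conditions: K2CO3, MeOH, 0 °C → rt
Reagents that add atoms: none
Why: Intramolecular Williamson closure displaces chloride at the primary carbon, so the C–O bond of the stereocentre is not broken.

Step 22
Reactants: 37 (2S)-2-[(3E)-3-methylhexa-3,5-dien-1-yl]oxirane
Product: 38 (4S,7E)-7-methyldeca-7,9-dien-1-yn-4-ol (fragment C)
Conditions: LiC≡CH·H2NCH2CH2NH2, DMSO, rt; aq. NH4Cl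
Reagents that add atoms: lithium acetylide ethylenediamine complex, [Li]C#C.NCCN
Why: SN2 opening of the terminal epoxide by acetylide at CH2 gives the homopropargylic alcohol with C21 still S.

## Assembly and ring closure

Step 23
Reactants: 28 tert-butyl{[(1E,3S,7Z)-1-iodo-2-methyl-10-(trimethylsilyl)deca-1,7-dien-9-yn-3-yl]oxy}dimethylsilane; 38 (4S,7E)-7-methyldeca-7,9-dien-1-yn-4-ol
Product: 39 (3E,7S,11E,13S,17Z)-13-[(tert-butyldimethylsilyl)oxy]-4,12-dimethyl-20-(trimethylsilyl)icosa-1,3,11,17-tetraene-9,19-diyn-7-ol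
Conditions: PdCl2(PPh3)2 (5 mol %), CuI (10 mol %), Et3N, degassed THF, rt
Reagents that add atoms: none
Why: Sonogashira coupling joins C17 to C18 with retention of the E vinyl geometry; the silyl-capped alkyne and the free hydroxyl do not interfere.

Step 24
Reactants: 39 (3E,7S,11E,13S,17Z)-13-[(tert-butyldimethylsilyl)oxy]-4,12-dimethyl-20-(trimethylsilyl)icosa-1,3,11,17-tetraene-9,19-diyn-7-ol
Product: 40 (3E,7S,11E,13S,17Z)-13-[(tert-butyldimethylsilyl)oxy]-4,12-dimethylicosa-1,3,11,17-tetraene-9,19-diyn-7-ol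
Conditions: K2CO3 (0.5 equiv), MeOH/THF, rt
Reagents that add atoms: none
Why: Methanolysis cleaves only the alkynyl C–Si bond; the secondary silyl ether is stable.

Step 25
Reactants: 40 (3E,7S,11E,13S,17Z)-13-[(tert-butyldimethylsilyl)oxy]-4,12-dimethylicosa-1,3,11,17-tetraene-9,19-diyn-7-ol; 13 (4R,6E)-7-iodo-4-methyl-3-methylidenehept-6-enoic acid
Product: 41 (3E,7S,11E,13S,17Z)-13-[(tert-butyldimethylsilyl)oxy]-4,12-dimethylicosa-1,3,11,17-tetraene-9,19-diyn-7-yl (4R,6E)-7-iodo-4-methyl-3-methylidenehept-6-enoate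
Conditions: 13 (1.3 equiv), N,N′-diisopropylcarbodiimide, 4-(dimethylamino)pyridine (0.1 equiv), CH2Cl2, 0 °C, 0.2 M
Reagents that add atoms: none
Why: Steglich esterification with retention at C21; the concentrated, cold reaction with only catalytic 4-(dimethylamino)pyridine is fast enough to outrun migration of the exo-methylene into conjugation.

Step 26
Reactants: 41 (3E,7S,11E,13S,17Z)-13-[(tert-butyldimethylsilyl)oxy]-4,12-dimethylicosa-1,3,11,17-tetraene-9,19-diyn-7-yl (4R,6E)-7-iodo-4-methyl-3-methylidenehept-6-enoate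
Product: 42 (5R,7E,11Z,16S,17E,22S)-16-[(tert-butyldimethylsilyl)oxy]-5,17-dimethyl-4-methylidene-22-[(3E)-3-methylhexa-3,5-dien-1-yl]-1-oxacyclodocosa-7,11,17-triene-9,19-diyn-2-one
Conditions: Pd(PPh3)4 (20 mol %), CuI (40 mol %), Et3N, degassed THF, rt, syringe-pump addition over 12 h to 1 mM
Reagents that add atoms: none
Why: Intramolecular Sonogashira macrocyclization forms C7–C8 and closes the 22-membered ring under high dilution; the amine is too weak to isomerise the β,γ-unsaturated ester.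

Step 27
Reactants: 42 (5R,7E,11Z,16S,17E,22S)-16-[(tert-butyldimethylsilyl)oxy]-5,17-dimethyl-4-methylidene-22-[(3E)-3-methylhexa-3,5-dien-1-yl]-1-oxacyclodocosa-7,11,17-triene-9,19-diyn-2-one
Product: 43 (5R,7E,9Z,11Z,16S,17E,19Z,22S)-16-[(tert-butyldimethylsilyl)oxy]-5,17-dimethyl-4-methylidene-22-[(3E)-3-methylhexa-3,5-dien-1-yl]-1-oxacyclodocosa-7,9,11,17,19-pentaen-2-one
Conditions: Zn dust activated with Cu(OAc)2 and AgNO3, MeOH/H2O/THF, 40 °C, dark
Reagents that add atoms: none
Why: Boland semi-reduction with Zn(Cu/Ag) reduces only alkynes conjugated to alkenes and does so cis, giving 8Z and 18Z (ring locants 9Z, 19Z) while the dienes, the exo-methylene and the ester are left alone.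

Step 28
Reactants: 43 (5R,7E,9Z,11Z,16S,17E,19Z,22S)-16-[(tert-butyldimethylsilyl)oxy]-5,17-dimethyl-4-methylidene-22-[(3E)-3-methylhexa-3,5-dien-1-yl]-1-oxacyclodocosa-7,9,11,17,19-pentaen-2-one
Product: 44 (5R,7E,9Z,11Z,16S,17E,19Z,22S)-16-hydroxy-5,17-dimethyl-4-methylidene-22-[(3E)-3-methylhexa-3,5-dien-1-yl]-1-oxacyclodocosa-7,9,11,17,19-pentaen-2-one (target)
Conditions: HF·pyridine, pyridine, THF, 0 °C → rt, dark
Reagents that add atoms: none
Why: Pyridine-buffered fluoride desilylation frees the C15 hydroxyl without ionising the dienylic alcohol or isomerising the polyene and the β,γ-unsaturated lactone.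

## Compound list

1 | (4S)-4-benzyl-3-propanoyl-1,3-oxazolidin-2-one | O=C1OC[C@H](Cc2ccccc2)N1C(=O)CC | starting material
2 | 3-bromo-1-(trimethylsilyl)prop-1-yne | C[Si](C)(C)C#CCBr | starting material
3 | sodium (1Z)-1-[(4S)-4-benzyl-2-oxo-1,3-oxazolidin-3-yl]prop-1-en-1-olate | O=C1OC[C@H](Cc2ccccc2)N1C(/[O-])=C/C.[Na+] | intermediate
4 | (4S)-4-benzyl-3-[(2R)-2-methyl-5-(trimethylsilyl)pent-4-ynoyl]-1,3-oxazolidin-2-one | O=C1OC[C@H](Cc2ccccc2)N1C(=O)[C@H](C)CC#C[Si](C)(C)C | intermediate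
5 | (2R)-N-methoxy-N,2-dimethyl-5-(trimethylsilyl)pent-4-ynamide | CON(C)C(=O)[C@H](C)CC#C[Si](C)(C)C | intermediate
6 | (3R)-3-methyl-6-(trimethylsilyl)hex-5-yn-2-one | CC(=O)[C@H](C)CC#C[Si](C)(C)C | intermediate
7 | potassium (3R)-3-methyl-6-(trimethylsilyl)hex-1-en-5-yn-2-olate | C=C([O-])[C@H](C)CC#C[Si](C)(C)C.[K+] | intermediate
8 | (3R)-3-methyl-6-(trimethylsilyl)hex-1-en-5-yn-2-yl trifluoromethanesulfonate | C=C(OS(=O)(=O)C(F)(F)F)[C@H](C)CC#C[Si](C)(C)C | intermediate
9 | methyl (4R)-4-methyl-3-methylidene-7-(trimethylsilyl)hept-6-ynoate | COC(=O)CC(=C)[C@H](C)CC#C[Si](C)(C)C | intermediate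
10 | methyl (4R)-4-methyl-3-methylidenehept-6-ynoate | COC(=O)CC(=C)[C@H](C)CC#C | intermediate
11 | chlorobis(cyclopentadienyl)[(1E,4R)-7-methoxy-4-methyl-5-methylidene-7-oxohept-1-en-1-yl]zirconium | COC(=O)CC(=C)[C@H](C)C/C=C/[Zr](Cl)(C1C=CC=C1)C1C=CC=C1 | intermediate
12 | methyl (4R,6E)-7-iodo-4-methyl-3-methylidenehept-6-enoate | COC(=O)CC(=C)[C@H](C)C/C=C/I | intermediate
13 | (4R,6E)-7-iodo-4-methyl-3-methylidenehept-6-enoic acid | OC(=O)CC(=C)[C@H](C)C/C=C/I | intermediate
14 | prop-2-yn-1-ol | C#CCO | starting material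
15 | [(1E)-3-(dimethylalumanyloxy)-2-methylprop-1-en-1-yl]dimethylalumane | C[Al](C)/C=C(\C)CO[Al](C)C | intermediate
16 | (2E)-3-iodo-2-methylprop-2-en-1-ol | I/C=C(\C)CO | intermediate
17 | (2E)-3-iodo-2-methylprop-2-enal | I/C=C(\C)C=O | intermediate
18 | 1-bromo-4-chlorobutane | ClCCCCBr | starting material
19 | (4-chlorobutyl)magnesium bromide | ClCCCC[Mg]Br | intermediate
20 | rac-(1E)-7-chloro-1-iodo-2-methylhept-1-en-3-ol | I/C=C(\C)C(O)CCCCCl | intermediate
21 | (1E)-7-chloro-1-iodo-2-methylhept-1-en-3-one | I/C=C(\C)C(=O)CCCCCl | intermediate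
22 | (1E,3S)-7-chloro-1-iodo-2-methylhept-1-en-3-ol | I/C=C(\C)[C@@H](O)CCCCCl | intermediate
23 | tert-butyl{[(1E,3S)-7-chloro-1-iodo-2-methylhept-1-en-3-yl]oxy}dimethylsilane | I/C=C(\C)[C@@H](O[Si](C)(C)C(C)(C)C)CCCCCl | intermediate
24 | tert-butyl{[(1E,3S)-1,7-diiodo-2-methylhept-1-en-3-yl]oxy}dimethylsilane | I/C=C(\C)[C@@H](O[Si](C)(C)C(C)(C)C)CCCCI | intermediate
25 | [(5S,6E)-5-[(tert-butyldimethylsilyl)oxy]-7-iodo-6-methylhept-6-en-1-yl]triphenylphosphonium iodide | I/C=C(\C)[C@@H](O[Si](C)(C)C(C)(C)C)CCCC[P+](c1ccccc1)(c1ccccc1)c1ccccc1.[I-] | intermediate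
26 | 3-(trimethylsilyl)prop-2-ynal | C[Si](C)(C)C#CC=O | starting material
27 | [(5S,6E)-5-[(tert-butyldimethylsilyl)oxy]-7-iodo-6-methylhept-6-en-1-ylidene]triphenyl-λ5-phosphane | I/C=C(\C)[C@@H](O[Si](C)(C)C(C)(C)C)CCCC=P(c1ccccc1)(c1ccccc1)c1ccccc1 | intermediate
28 | tert-butyl{[(1E,3S,7Z)-1-iodo-2-methyl-10-(trimethylsilyl)deca-1,7-dien-9-yn-3-yl]oxy}dimethylsilane | I/C=C(\C)[C@@H](O[Si](C)(C)C(C)(C)C)CCC/C=C\C#C[Si](C)(C)C | intermediate
29 | (2S)-2-(chloromethyl)oxirane | ClC[C@@H]1CO1 | starting material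
30 | 1-(trimethylsilyl)prop-1-yne | CC#C[Si](C)(C)C | starting material
31 | [3-(trimethylsilyl)prop-2-yn-1-yl]lithium | [Li]CC#C[Si](C)(C)C | intermediate
32 | (2S)-1-chloro-6-(trimethylsilyl)hex-5-yn-2-ol | ClC[C@@H](O)CCC#C[Si](C)(C)C | intermediate
33 | (2S)-1-chlorohex-5-yn-2-ol | ClC[C@@H](O)CCC#C | intermediate
34 | [(1E,5S)-6-chloro-5-(dimethylalumanyloxy)-2-methylhex-1-en-1-yl]dimethylalumane | ClC[C@@H](O[Al](C)C)CC/C(C)=C/[Al](C)C | intermediate
35 | (2S,5E)-1-chloro-6-iodo-5-methylhex-5-en-2-ol | ClC[C@@H](O)CC/C(C)=C/I | intermediate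
36 | (2S,5E)-1-chloro-5-methylocta-5,7-dien-2-ol | ClC[C@@H](O)CC/C(C)=C/C=C | intermediate
37 | (2S)-2-[(3E)-3-methylhexa-3,5-dien-1-yl]oxirane | C1[C@@H](O1)CC/C(C)=C/C=C | intermediate
38 | (4S,7E)-7-methyldeca-7,9-dien-1-yn-4-ol | C#CC[C@@H](O)CC/C(C)=C/C=C | intermediate
39 | (3E,7S,11E,13S,17Z)-13-[(tert-butyldimethylsilyl)oxy]-4,12-dimethyl-20-(trimethylsilyl)icosa-1,3,11,17-tetraene-9,19-diyn-7-ol | C=C/C=C(\C)CC[C@H](O)CC#C/C=C(\C)[C@@H](O[Si](C)(C)C(C)(C)C)CCC/C=C\C#C[Si](C)(C)C | intermediate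
40 | (3E,7S,11E,13S,17Z)-13-[(tert-butyldimethylsilyl)oxy]-4,12-dimethylicosa-1,3,11,17-tetraene-9,19-diyn-7-ol | C=C/C=C(\C)CC[C@H](O)CC#C/C=C(\C)[C@@H](O[Si](C)(C)C(C)(C)C)CCC/C=C\C#C | intermediate
41 | (3E,7S,11E,13S,17Z)-13-[(tert-butyldimethylsilyl)oxy]-4,12-dimethylicosa-1,3,11,17-tetraene-9,19-diyn-7-yl (4R,6E)-7-iodo-4-methyl-3-methylidenehept-6-enoate | C=C/C=C(\C)CC[C@H](OC(=O)CC(=C)[C@H](C)C/C=C/I)CC#C/C=C(\C)[C@@H](O[Si](C)(C)C(C)(C)C)CCC/C=C\C#C | intermediate
42 | (5R,7E,11Z,16S,17E,22S)-16-[(tert-butyldimethylsilyl)oxy]-5,17-dimethyl-4-methylidene-22-[(3E)-3-methylhexa-3,5-dien-1-yl]-1-oxacyclodocosa-7,11,17-triene-9,19-diyn-2-one | C=C/C=C(\C)CC[C@H]1CC#C/C=C(\C)[C@@H](O[Si](C)(C)C(C)(C)C)CCC/C=C\C#C/C=C/C[C@@H](C)C(=C)CC(=O)O1 | intermediate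
43 | (5R,7E,9Z,11Z,16S,17E,19Z,22S)-16-[(tert-butyldimethylsilyl)oxy]-5,17-dimethyl-4-methylidene-22-[(3E)-3-methylhexa-3,5-dien-1-yl]-1-oxacyclodocosa-7,9,11,17,19-pentaen-2-one | C=C/C=C(\C)CC[C@H]1C/C=C\C=C(/C)[C@@H](O[Si](C)(C)C(C)(C)C)CCC\C=C/C=C\C=C\C[C@@H](C)C(=C)CC(=O)O1 | intermediate
44 | (5R,7E,9Z,11Z,16S,17E,19Z,22S)-16-hydroxy-5,17-dimethyl-4-methylidene-22-[(3E)-3-methylhexa-3,5-dien-1-yl]-1-oxacyclodocosa-7,9,11,17,19-pentaen-2-one | C=C/C=C(\C)CC[C@H]1C/C=C\C=C(/C)[C@@H](O)CCC\C=C/C=C\C=C\C[C@@H](C)C(=C)CC(=O)O1 | target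

## Step count and risks

Total step count: 28 (fragment A steps 1–8, fragment B steps 9–16, fragment C steps 17–22, assembly steps 23–28).

Longest linear sequence: 14 steps (steps 9–16, then 23–28), which is half of the total.

The three steps most likely to fail:

Step 26 (ring closure by Sonogashira coupling). At 1 mM the vinyl-palladium intermediate may still find another molecule or the copper acetylide may dimerise, giving oligomers instead of the 22-membered ring. The fallback closes the ring at the ester bond instead. It sets out from 40 and 13, which are joined by an intermolecular Sonogashira coupling (Pd(PPh3)4, CuI, excess Et3N, THF, rt; the free acid is tolerated as its ammonium salt) to the open-chain hydroxy acid (4R,6E,10Z,15S,16E,21S,24E)-15-[(tert-butyldimethylsilyl)oxy]-21-hydroxy-4,16,24-trimethyl-3-methylideneheptacosa-6,10,16,24,26-pentaene-8,18-diynoic acid F1. A Shiina macrolactonization of this acid (2-methyl-6-nitrobenzoic anhydride, 4-(dimethylamino)pyridine, CH2Cl2, slow addition to 2 mM, rt) comes back to the route at 42.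

Step 5 (coupling of the Reformatsky reagent with the vinyl triflate). The zinc enolate may couple sluggishly or the product may isomerise on the metal. The fallback builds the same ester through a symmetric 2-substituted allyl system. It sets out from 8, which is hydroxymethylated by Stille coupling with (tributylstannyl)methanol (Pd(PPh3)4, LiCl, 1,4-dioxane, 90 °C) to (3R)-3-methyl-2-methylidene-6-(trimethylsilyl)hex-5-yn-1-ol F2. Methyl chloroformate and pyridine (CH2Cl2, 0 °C) turn it into methyl (3R)-3-methyl-2-methylidene-6-(trimethylsilyl)hex-5-yn-1-yl carbonate F3. Decarboxylative carbonylation (Pd(OAc)2, PPh3, CO 10 bar, toluene, 50 °C) then inserts CO at either of the two equivalent allyl termini, returns the methoxide to the acyl group, and comes back to the route at 9.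

Step 25 (esterification of the 3-methylidene acid). The acyl-pyridinium of 13 has a doubly activated CH2 and can lose a proton, which would deliver the conjugated 3-methyl-2-enoate. The fallback removes base and acyl-pyridinium altogether. It sets out from 13, which adds to ethoxyacetylene under [RuCl2(p-cymene)]2 catalysis (1 mol %, acetone, rt) to give 1-ethoxyethenyl (4R,6E)-7-iodo-4-methyl-3-methylidenehept-6-enoate F4. Acid-catalysed acyl transfer from this enol ester to 40 (camphorsulfonic acid 5 mol %, 1,2-dichloroethane, 40 °C) comes back to the route at 41.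

## Further compounds

F1 | step 26 | (4R,6E,10Z,15S,16E,21S,24E)-15-[(tert-butyldimethylsilyl)oxy]-21-hydroxy-4,16,24-trimethyl-3-methylideneheptacosa-6,10,16,24,26-pentaene-8,18-diynoic acid | C=C/C=C(\C)CC[C@H](O)CC#C/C=C(\C)[C@@H](O[Si](C)(C)C(C)(C)C)CCC/C=C\C#C/C=C/C[C@@H](C)C(=C)CC(=O)O
F2 | step 5 | (3R)-3-methyl-2-methylidene-6-(trimethylsilyl)hex-5-yn-1-ol | OCC(=C)[C@H](C)CC#C[Si](C)(C)C
F3 | step 5 | methyl (3R)-3-methyl-2-methylidene-6-(trimethylsilyl)hex-5-yn-1-yl carbonate | COC(=O)OCC(=C)[C@H](C)CC#C[Si](C)(C)C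
F4 | step 25 | 1-ethoxyethenyl (4R,6E)-7-iodo-4-methyl-3-methylidenehept-6-enoate | CCOC(=C)OC(=O)CC(=C)[C@H](C)C/C=C/I
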